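Ring B (the bromohydrin cyclohexane) is read as a masked 4-substituted cyclohex-2-enone: its carbinol carbon C(CH3)OH is the old carbonyl, the CHBr–CH2 bond the old C=C, and the CH that carries the side chain the old γ-carbon. One organocatalytic Michael/aldol annulation of a lactic-acid-derived aldehyde (quaternary carbinol centre already in place) with methyl vinyl ketone therefore forms the CH–CH2 bond remote from bromine and the CHBr–CH2 bond, sets the ring CH stereocentre, and leaves the enone for bromine and methyl delivery. Ring A comes from an enantiospecific bromonium cyclisation; a Julia–Kocienski olefination joins the halves.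

Key step: step 4

Assumption: the facial selectivities of the (R)-prolinol silyl ether (step 4) and of the D-fructose-derived ketone (step 13) are taken from the accepted transition-state models for these catalysts; should either prove opposite, the enantiomeric catalyst is used.

**Fragment B (ring B with the carbinol side chain)**

Step 1
Reactants: 1 (R)-lactic acid; 2 pivalaldehyde
Product: 3 (2R,5R)-2-tert-butyl-5-methyl-1,3-dioxolan-4-one
Conditions: p-TsOH·H2O (cat.), H2SO4 (cat.), pentane, reflux, Dean–Stark; crystallisation from pentane–Et2O, −78 °C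
Reagents that add atoms: none
Why: Acid-catalysed acetalisation under equilibrating conditions favours the cis-2,5-disubstituted dioxolanone and crystallisation removes the trans isomer, so the untouched lactic acid stereocentre fixes the acetal carbon (2R).

Step 2
Reactants: 3 (2R,5R)-2-tert-butyl-5-methyl-1,3-dioxolan-4-one; 4 allyl bromide
Product: 6 (2R,5S)-2-tert-butyl-5-methyl-5-(prop-2-en-1-yl)-1,3-dioxolan-4-one, via lithium enolate 5 (not isolated)
Conditions: LiN(i-Pr)2, THF, −78 °C; then 4, −78 → −20 °C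
Reagents that add atoms: none
Why: Enolate alkylation with self-regeneration of the stereocentre: the tert-butyl group on the acetal carbon shields one face of the planar enolate, so allyl bromide enters trans to it and the quaternary carbinol centre (5S, the later side-chain carbinol) is formed.

Step 3
Reactants: 6 (2R,5S)-2-tert-butyl-5-methyl-5-(prop-2-en-1-yl)-1,3-dioxolan-4-one
Product: 8 2-[(2R,4S)-2-tert-butyl-4-methyl-5-oxo-1,3-dioxolan-4-yl]acetaldehyde, via ozonide 7 (not isolated)
Conditions: O3, CH2Cl2, −78 °C; then Me2S, −78 °C → rt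
Reagents that add atoms: ozone, O=[O+][O-]
Why: Ozonolysis of the terminal alkene with reductive work-up gives the aldehyde; the neighbouring quaternary centre cannot epimerise.

Step 4
Reactants: 8 2-[(2R,4S)-2-tert-butyl-4-methyl-5-oxo-1,3-dioxolan-4-yl]acetaldehyde; 9 methyl vinyl ketone
Product: 11 (4S)-4-[(2R,4S)-2-tert-butyl-4-methyl-5-oxo-1,3-dioxolan-4-yl]cyclohex-2-en-1-one, via keto aldehyde 10 (not isolated)
Conditions: (R)-α,α-diphenylprolinol trimethylsilyl ether (10 mol %), ethyl 3,4-dihydroxybenzoate (20 mol %), CH2Cl2, 4 °C; then p-TsOH·H2O (20 mol %), toluene, 4 Å molecular sieves, 45 °C, same flask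
Reagents that add atoms: none
Why: The amine condenses with 8 to an (E)-enamine whose α-carbon adds to the β-carbon of 9 on the face away from the CPh2(OSiMe3) group (first bond, ring CH–CH2), and hydrolysis releases keto aldehyde 10; acid then enolises the methyl ketone toward CH3, the enol closes onto the aldehyde and water is lost to give enone 11 (second bond, the later CHBr–CH2 bond). The closest known reaction type is the prolinol-ether-catalysed Michael addition of aldehydes to methyl vinyl ketone followed by aldol condensation, an asymmetric Robinson-type annulation to 4-substituted cyclohex-2-enones. Ring B closes in a 6-(enolendo)-exo-trig aldol, the only sensible mode because enolisation toward the CH2 side could only give a four-membered ring. The new ring stereocentre (4S) is set by the catalyst, the (R)-catalyst being chosen by analogy with its nitroalkene additions, and the adjacent lactic-acid-derived quaternary centre is expected to act as a spectator. The step needs conjugate addition to outrun self-aldol of 8, which the slowly self-condensing neopentyl-type aldehyde and the reactive enone should secure, and it needs the γ-stereocentre to survive dehydration, which mild acid at 45 °C should allow.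

Step 5
Reactants: 11 (4S)-4-[(2R,4S)-2-tert-butyl-4-methyl-5-oxo-1,3-dioxolan-4-yl]cyclohex-2-en-1-one
Product: 13 (4S)-2-bromo-4-[(2R,4S)-2-tert-butyl-4-methyl-5-oxo-1,3-dioxolan-4-yl]cyclohex-2-en-1-one, via dibromide 12 (not isolated)
Conditions: Br2, CH2Cl2, 0 °C; then Et3N, 0 °C → rt
Reagents that add atoms: bromine, BrBr
Why: α-Bromination of an enone by bromine addition to the C=C bond and E1cB loss of HBr (acidic α-hydrogen, β-bromide leaving) places bromine on the carbon that came from the methyl group of 9; the γ-stereocentre is not touched.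

Step 6
Reactants: 13 (4S)-2-bromo-4-[(2R,4S)-2-tert-butyl-4-methyl-5-oxo-1,3-dioxolan-4-yl]cyclohex-2-en-1-one
Product: 15 (2S,4S)-2-bromo-4-[(2R,4S)-2-tert-butyl-4-methyl-5-oxo-1,3-dioxolan-4-yl]cyclohexan-1-one, via lithium bromoenolate 14 (not isolated)
Conditions: LiBH(s-Bu)3 (1.05 equiv), THF, −78 °C; then AcOH in THF, −78 °C
Reagents that add atoms: none
Why: Conjugate hydride reduction of the β-unsubstituted cyclohexenone by the bulky borohydride gives the bromoenolate, and kinetic protonation from the axial direction of the half-chair (bulky ring substituent equatorial) should leave bromine equatorial, cis to that substituent (2S).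

Step 7
Reactants: 15 (2S,4S)-2-bromo-4-[(2R,4S)-2-tert-butyl-4-methyl-5-oxo-1,3-dioxolan-4-yl]cyclohexan-1-one
Product: 16 (2R,5S)-5-[(1S,3S,4R)-3-bromo-4-hydroxy-4-methylcyclohexyl]-2-tert-butyl-5-methyl-1,3-dioxolan-4-one
Conditions: MeLi, CeCl3, THF, −78 °C; aq. NH4Cl
Reagents that add atoms: methyllithium, [Li]C
Why: Organocerium 1,2-addition (weakly basic, so the α-bromo ketone is not enolised and the hindered lactone is spared) should deliver methyl equatorially, trans to the neighbouring equatorial bromine, giving the axial tertiary alcohol cis to bromine and to the side chain (4R).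

Step 8
Reactants: 16 (2R,5S)-5-[(1S,3S,4R)-3-bromo-4-hydroxy-4-methylcyclohexyl]-2-tert-butyl-5-methyl-1,3-dioxolan-4-one
Product: 17 (2S)-2-[(1S,3S,4R)-3-bromo-4-hydroxy-4-methylcyclohexyl]propane-1,2-diol
Conditions: LiBH4, THF–MeOH, 0 °C → rt
Reagents that add atoms: none
Why: Hydride reduction of the lactone carbonyl collapses the acetal (pivalaldehyde is reduced on) and frees the 1,2-diol, while LiBH4 leaves the secondary bromide alone; no stereocentre changes.

Step 9
Reactants: 17 (2S)-2-[(1S,3S,4R)-3-bromo-4-hydroxy-4-methylcyclohexyl]propane-1,2-diol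
Product: 18 (2S)-2-[(1S,3S,4R)-3-bromo-4-methyl-4-(triethylsilyloxy)cyclohexyl]-1,2-bis(triethylsilyloxy)propane
Conditions: Et3SiOTf, 2,6-lutidine, CH2Cl2, −78 → 0 °C
Reagents that add atoms: triethylsilyl trifluoromethanesulfonate, CC[Si](CC)(CC)OS(=O)(=O)C(F)(F)F
Why: Silyl triflate with a hindered pyridine base silylates the primary and both tertiary hydroxyls, which protects the tertiary alkoxide positions against Smiles-type side reactions and rearrangement of the bromohydrin in step 20.

Step 10
Reactants: 18 (2S)-2-[(1S,3S,4R)-3-bromo-4-methyl-4-(triethylsilyloxy)cyclohexyl]-1,2-bis(triethylsilyloxy)propane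
Product: 19 (2S)-2-[(1S,3S,4R)-3-bromo-4-methyl-4-(triethylsilyloxy)cyclohexyl]-2-(triethylsilyloxy)propanal
Conditions: (COCl)2, DMSO, CH2Cl2, −78 → −30 °C; then Et3N, −78 → 0 °C
Reagents that add atoms: none
Why: Swern conditions cleave and oxidise primary triethylsilyl ethers directly while tertiary silyl ethers are inert, and the quaternary α-carbon of the aldehyde cannot epimerise.

**Fragment A (ring A sulfone)**

Step 11
Reactants: 20 6-methylhept-5-en-2-one; 21 dimethyl carbonate
Product: 22 methyl 7-methyl-3-oxooct-6-enoate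
Conditions: NaH, THF, reflux; aq. HCl work-up
Reagents that add atoms: none
Why: Claisen-type C-acylation of the methyl-side ketone enolate with dimethyl carbonate, driven by formation of the stabilised β-keto ester enolate.

Step 12
Reactants: 22 methyl 7-methyl-3-oxooct-6-enoate
Product: 23 methyl 3-[(tert-butyldimethylsilyl)oxy]-7-methylocta-2,6-dienoate (E/Z mixture, geometry not relevant)
Conditions: t-BuMe2SiOTf, Et3N, CH2Cl2, 0 °C
Reagents that add atoms: tert-butyldimethylsilyl trifluoromethanesulfonate, CC(C)(C)[Si](C)(C)OS(=O)(=O)C(F)(F)F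
Why: Soft enolisation and O-silylation of the β-keto ester mask the acidic methylene for the oxidation and fix the carbon π-nucleophile (oxygen blocked) for the cyclisation in step 15.

Step 13
Reactants: 23 methyl 3-[(tert-butyldimethylsilyl)oxy]-7-methylocta-2,6-dienoate
Product: 24 methyl 3-[(tert-butyldimethylsilyl)oxy]-5-[(2R)-3,3-dimethyloxiran-2-yl]pent-2-enoate
Conditions: D-fructose-derived ketone catalyst (30 mol %), KHSO5 (as 2KHSO5·KHSO4·K2SO4), K2CO3, Bu4NHSO4, MeCN–CH2(OMe)2–aq. Na2B4O7 buffer, 0 °C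
Reagents that add atoms: potassium peroxymonosulfate, [K+].[O-]S(=O)(=O)OO
Why: Shi asymmetric epoxidation: the chiral dioxirane attacks the electron-rich trisubstituted alkene through a spiro transition state to give the (R)-epoxide, the ester-conjugated silyl enol ether being the less reactive alkene.

Step 14
Reactants: 24 methyl 3-[(tert-butyldimethylsilyl)oxy]-5-[(2R)-3,3-dimethyloxiran-2-yl]pent-2-enoate
Product: 25 methyl (6R)-7-bromo-3-[(tert-butyldimethylsilyl)oxy]-6-hydroxy-7-methyloct-2-enoate
Conditions: LiBr, AcOH, THF, 0 °C → rt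
Reagents that add atoms: lithium bromide, [Li+].[Br-]
Why: Acid-assisted opening of the trisubstituted epoxide by bromide at the tertiary carbon (Markovnikov halohydrin formation) leaves the secondary carbinol stereocentre (6R) untouched.

Step 15
Reactants: 25 methyl (6R)-7-bromo-3-[(tert-butyldimethylsilyl)oxy]-6-hydroxy-7-methyloct-2-enoate
Product: 28 methyl (1S,3S)-3-bromo-2,2-dimethyl-6-oxocyclohexane-1-carboxylate, via triflate 26 (not isolated), via bromonium triflate 27 (not isolated)
Conditions: Tf2O, 2,6-di-tert-butyl-4-methylpyridine, CH2Cl2, −78 → −20 °C; aq. NaHCO3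
Reagents that add atoms: none
Why: Bromonium-initiated cation–olefin cyclisation in its enantiospecific form: the neighbouring tertiary bromine displaces the secondary triflate with inversion to give an enantiopure bromonium ion, which the silyl enol ether carbon opens at the tertiary carbon through a chair transition state, so bromine ends equatorial (3S) and the epimerisable ester-bearing carbon settles cis to it (1S).

Step 16
Reactants: 28 methyl (1S,3S)-3-bromo-2,2-dimethyl-6-oxocyclohexane-1-carboxylate
Product: 29 methyl (1R,3S)-3-bromo-2,2-dimethyl-6-methylidenecyclohexane-1-carboxylate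
Conditions: Zn dust, CH2Br2, TiCl4, THF–CH2Cl2, 0 °C → rt
Reagents that add atoms: dibromomethane, BrCBr
Why: Takai–Lombardo methylenation: the non-basic gem-dimetallic reagent converts the hindered, enolisable ketone into the exocyclic alkene without touching ester or bromide and without epimerising the ester-bearing carbon, so the alkene position is unambiguous.

Step 17
Reactants: 29 methyl (1R,3S)-3-bromo-2,2-dimethyl-6-methylidenecyclohexane-1-carboxylate
Product: 30 [(1R,3S)-3-bromo-2,2-dimethyl-6-methylidenecyclohexyl]methanol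
Conditions: i-Bu2AlH, CH2Cl2, −78 → 0 °C; aq. potassium sodium tartrate
Reagents that add atoms: none
Why: Ester reduction to the primary alcohol; the secondary bromide and the alkene are inert at low temperature.

Step 18
Reactants: 30 [(1R,3S)-3-bromo-2,2-dimethyl-6-methylidenecyclohexyl]methanol
Product: 31 5-({[(1R,3S)-3-bromo-2,2-dimethyl-6-methylidenecyclohexyl]methyl}sulfanyl)-1-phenyl-1H-tetrazole
Conditions: 1-phenyl-1H-tetrazole-5-thiol, PPh3, diisopropyl azodicarboxylate, THF, 0 °C → rt
Reagents that add atoms: 1-phenyl-1H-tetrazole-5-thiol, Sc1nnnn1-c1ccccc1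
Why: Mitsunobu thioetherification of the primary (not neopentyl) alcohol; no stereocentre is involved.

Step 19
Reactants: 31 5-({[(1R,3S)-3-bromo-2,2-dimethyl-6-methylidenecyclohexyl]methyl}sulfanyl)-1-phenyl-1H-tetrazole
Product: 32 5-({[(1R,3S)-3-bromo-2,2-dimethyl-6-methylidenecyclohexyl]methyl}sulfonyl)-1-phenyl-1H-tetrazole
Conditions: (NH4)6Mo7O24·4H2O (10 mol %), 30% aq. H2O2, EtOH, 0 °C → rt
Reagents that add atoms: hydrogen peroxide, OO
Why: Molybdate-catalysed peroxide oxidation of the sulfide to the sulfone, conditions under which an unactivated 1,1-disubstituted alkene is not expected to be epoxidised.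

**Union and end game**

Step 20
Reactants: 32 5-({[(1R,3S)-3-bromo-2,2-dimethyl-6-methylidenecyclohexyl]methyl}sulfonyl)-1-phenyl-1H-tetrazole; 19 (2S)-2-[(1S,3S,4R)-3-bromo-4-methyl-4-(triethylsilyloxy)cyclohexyl]-2-(triethylsilyloxy)propanal
Product: 34 bis(triethylsilyl) ether of the target, via potassium sulfonyl carbanion 33 (not isolated)
Conditions: KN(SiMe3)2, DME, −60 °C; then 19, −60 °C → rt
Reagents that add atoms: none
Why: Julia–Kocienski olefination: the metalated tetrazolyl sulfone adds to the non-enolisable aldehyde, Smiles rearrangement and loss of SO2 and tetrazololate follow, and the potassium counter-ion in DME favours the anti adduct and hence the (E)-alkene; both equatorial bromides lack an anti-periplanar hydrogen, so elimination of HBr is not expected.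

Step 21
Reactants: 34 bis(triethylsilyl) ether of the target
Product: 35 (1R,2S,4S)-2-bromo-4-[(2S,3E)-4-[(1R,3S)-3-bromo-2,2-dimethyl-6-methylidenecyclohexyl]-2-hydroxybut-3-en-2-yl]-1-methylcyclohexan-1-ol
Conditions: HF·pyridine, pyridine–THF, 0 °C → rt
Reagents that add atoms: none
Why: Fluoride-mediated cleavage of both tertiary silyl ethers under buffered, non-basic conditions that should spare the cis-bromohydrin and the tertiary allylic alcohol.

**Compound list**

1 | (R)-lactic acid | C[C@@H](O)C(=O)O | starting material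
2 | pivalaldehyde | CC(C)(C)C=O | starting material
3 | (2R,5R)-2-tert-butyl-5-methyl-1,3-dioxolan-4-one | C[C@H]1O[C@@H](C(C)(C)C)OC1=O | intermediate
4 | allyl bromide | C=CCBr | starting material
5 | lithium (2R)-2-tert-butyl-5-methyl-1,3-dioxol-4-olate (not isolated) | CC1=C([O-])O[C@H](C(C)(C)C)O1.[Li+] | intermediate
6 | (2R,5S)-2-tert-butyl-5-methyl-5-(prop-2-en-1-yl)-1,3-dioxolan-4-one | O=C1O[C@H](C(C)(C)C)O[C@@]1(C)CC=C | intermediate
7 | (2R,5S)-2-tert-butyl-5-methyl-5-(1,2,4-trioxolan-3-ylmethyl)-1,3-dioxolan-4-one (ozonide, not isolated) | O=C1O[C@H](C(C)(C)C)O[C@@]1(C)CC1OCOO1 | intermediate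
8 | 2-[(2R,4S)-2-tert-butyl-4-methyl-5-oxo-1,3-dioxolan-4-yl]acetaldehyde | O=C1O[C@H](C(C)(C)C)O[C@@]1(C)CC=O | intermediate
9 | methyl vinyl ketone (but-3-en-2-one) | CC(=O)C=C | starting material
10 | (2R)-2-[(2R,4S)-2-tert-butyl-4-methyl-5-oxo-1,3-dioxolan-4-yl]-5-oxohexanal (not isolated) | O=C1O[C@H](C(C)(C)C)O[C@@]1(C)[C@H](C=O)CCC(C)=O | intermediate
11 | (4S)-4-[(2R,4S)-2-tert-butyl-4-methyl-5-oxo-1,3-dioxolan-4-yl]cyclohex-2-en-1-one | O=C1O[C@H](C(C)(C)C)O[C@@]1(C)[C@H]1CCC(=O)C=C1 | intermediate
12 | 2,3-dibromide of 11 (trans addition product, side-chain carbon unchanged, not isolated) | O=C1O[C@H](C(C)(C)C)O[C@@]1(C)[C@H]1CCC(=O)C(Br)C1Br | intermediate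
13 | (4S)-2-bromo-4-[(2R,4S)-2-tert-butyl-4-methyl-5-oxo-1,3-dioxolan-4-yl]cyclohex-2-en-1-one | O=C1O[C@H](C(C)(C)C)O[C@@]1(C)[C@H]1CCC(=O)C(Br)=C1 | intermediate
14 | lithium (4S)-2-bromo-4-[(2R,4S)-2-tert-butyl-4-methyl-5-oxo-1,3-dioxolan-4-yl]cyclohex-1-en-1-olate (not isolated) | O=C1O[C@H](C(C)(C)C)O[C@@]1(C)[C@H]1CCC([O-])=C(Br)C1.[Li+] | intermediate
15 | (2S,4S)-2-bromo-4-[(2R,4S)-2-tert-butyl-4-methyl-5-oxo-1,3-dioxolan-4-yl]cyclohexan-1-one | O=C1O[C@H](C(C)(C)C)O[C@@]1(C)[C@H]1CCC(=O)[C@@H](Br)C1 | intermediate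
16 | (2R,5S)-5-[(1S,3S,4R)-3-bromo-4-hydroxy-4-methylcyclohexyl]-2-tert-butyl-5-methyl-1,3-dioxolan-4-one | O=C1O[C@H](C(C)(C)C)O[C@@]1(C)[C@H]1CC[C@@](C)(O)[C@@H](Br)C1 | intermediate
17 | (2S)-2-[(1S,3S,4R)-3-bromo-4-hydroxy-4-methylcyclohexyl]propane-1,2-diol | OC[C@@](C)(O)[C@H]1CC[C@@](C)(O)[C@@H](Br)C1 | intermediate
18 | (2S)-2-[(1S,3S,4R)-3-bromo-4-methyl-4-(triethylsilyloxy)cyclohexyl]-1,2-bis(triethylsilyloxy)propane | CC[Si](CC)(CC)OC[C@@](C)(O[Si](CC)(CC)CC)[C@H]1CC[C@@](C)(O[Si](CC)(CC)CC)[C@@H](Br)C1 | intermediate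
19 | (2S)-2-[(1S,3S,4R)-3-bromo-4-methyl-4-(triethylsilyloxy)cyclohexyl]-2-(triethylsilyloxy)propanal | O=C[C@@](C)(O[Si](CC)(CC)CC)[C@H]1CC[C@@](C)(O[Si](CC)(CC)CC)[C@@H](Br)C1 | intermediate
20 | 6-methylhept-5-en-2-one | CC(=O)CCC=C(C)C | starting material
21 | dimethyl carbonate | COC(=O)OC | starting material
22 | methyl 7-methyl-3-oxooct-6-enoate | COC(=O)CC(=O)CCC=C(C)C | intermediate
23 | methyl 3-[(tert-butyldimethylsilyl)oxy]-7-methylocta-2,6-dienoate (E/Z mixture) | COC(=O)C=C(O[Si](C)(C)C(C)(C)C)CCC=C(C)C | intermediate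
24 | methyl 3-[(tert-butyldimethylsilyl)oxy]-5-[(2R)-3,3-dimethyloxiran-2-yl]pent-2-enoate | COC(=O)C=C(O[Si](C)(C)C(C)(C)C)CC[C@H]1OC1(C)C | intermediate
25 | methyl (6R)-7-bromo-3-[(tert-butyldimethylsilyl)oxy]-6-hydroxy-7-methyloct-2-enoate | COC(=O)C=C(O[Si](C)(C)C(C)(C)C)CC[C@@H](O)C(C)(C)Br | intermediate
26 | methyl (6R)-7-bromo-3-[(tert-butyldimethylsilyl)oxy]-7-methyl-6-(trifluoromethanesulfonyloxy)oct-2-enoate (not isolated) | COC(=O)C=C(O[Si](C)(C)C(C)(C)C)CC[C@@H](OS(=O)(=O)C(F)(F)F)C(C)(C)Br | intermediate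
27 | bromonium ion from 26, as its triflate (not isolated) | COC(=O)C=C(O[Si](C)(C)C(C)(C)C)CC[C@@H]1[Br+]C1(C)C.[O-]S(=O)(=O)C(F)(F)F | intermediate
28 | methyl (1S,3S)-3-bromo-2,2-dimethyl-6-oxocyclohexane-1-carboxylate | O=C1CC[C@H](Br)C(C)(C)[C@@H]1C(=O)OC | intermediate
29 | methyl (1R,3S)-3-bromo-2,2-dimethyl-6-methylidenecyclohexane-1-carboxylate | C=C1CC[C@H](Br)C(C)(C)[C@@H]1C(=O)OC | intermediate
30 | [(1R,3S)-3-bromo-2,2-dimethyl-6-methylidenecyclohexyl]methanol | C=C1CC[C@H](Br)C(C)(C)[C@@H]1CO | intermediate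
31 | 5-({[(1R,3S)-3-bromo-2,2-dimethyl-6-methylidenecyclohexyl]methyl}sulfanyl)-1-phenyl-1H-tetrazole | C=C1CC[C@H](Br)C(C)(C)[C@@H]1CSc1nnnn1-c1ccccc1 | intermediate
32 | 5-({[(1R,3S)-3-bromo-2,2-dimethyl-6-methylidenecyclohexyl]methyl}sulfonyl)-1-phenyl-1H-tetrazole | C=C1CC[C@H](Br)C(C)(C)[C@@H]1CS(=O)(=O)c1nnnn1-c1ccccc1 | intermediate
33 | potassium salt of α-deprotonated 32 (not isolated) | C=C1CC[C@H](Br)C(C)(C)[C@@H]1[CH-]S(=O)(=O)c1nnnn1-c1ccccc1.[K+] | intermediate
34 | bis(triethylsilyl) ether of the target: (E)-alkene, both tertiary hydroxyls silylated | C=C1CC[C@H](Br)C(C)(C)[C@@H]1/C=C/[C@@](C)(O[Si](CC)(CC)CC)[C@H]1CC[C@@](C)(O[Si](CC)(CC)CC)[C@@H](Br)C1 | intermediate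
35 | (1R,2S,4S)-2-bromo-4-[(2S,3E)-4-[(1R,3S)-3-bromo-2,2-dimethyl-6-methylidenecyclohexyl]-2-hydroxybut-3-en-2-yl]-1-methylcyclohexan-1-ol | C=C1CC[C@H](Br)C(C)(C)[C@@H]1/C=C/[C@@](C)(O)[C@H]1CC[C@@](C)(O)[C@@H](Br)C1 | target

**Totals and risks**

Total step count: 21. Longest linear sequence: 12 steps (steps 1–10, then 20 and 21).

Steps most likely to fail:

1. Step 15. Ionisation may be diverted into loss of HBr or a hydride shift, the anhydride may attack the silyl enol ether, oxygen rather than carbon may close the ring, or enantiopurity may erode through bromonium transfer between alkenes. The fallback sets out from 23 and returns at 30. Direct bromonium cyclisation of achiral 23 with Et2SBr·SbCl5Br in MeNO2 at −25 °C should give the racemic keto ester, that is 28 together with its enantiomer methyl (1R,3R)-3-bromo-2,2-dimethyl-6-oxocyclohexane-1-carboxylate F1. The conditions of steps 16 and 17 applied to the racemate should give 29 with methyl (1S,3R)-3-bromo-2,2-dimethyl-6-methylidenecyclohexane-1-carboxylate F2, and then 30 with [(1S,3R)-3-bromo-2,2-dimethyl-6-methylidenecyclohexyl]methanol F3. Kinetic resolution by lipase-catalysed acetylation (lipase taken from a screening panel, vinyl acetate) is expected to acetylate one enantiomer; the enzyme is chosen so that F3 is converted into [(1S,3R)-3-bromo-2,2-dimethyl-6-methylidenecyclohexyl]methyl acetate F4 while 30 is recovered and enters step 18.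

2. Step 6. Carbonyl (1,2) reduction or loss of bromine may compete with conjugate reduction, protonation may not be axial-selective, and the α-bromo ketone may epimerise during isolation. The fallback sets out from 11 and returns at 15. Conjugate reduction of 11 with LiBH(s-Bu)3 and trapping with Me3SiCl should give (2R,5S)-2-tert-butyl-5-methyl-5-[(1S)-4-(trimethylsilyloxy)cyclohex-3-en-1-yl]-1,3-dioxolan-4-one F5. N-Bromosuccinimide should brominate F5 regiospecifically, mainly to the axial epimer (2R,4S)-2-bromo-4-[(2R,4S)-2-tert-butyl-4-methyl-5-oxo-1,3-dioxolan-4-yl]cyclohexan-1-one F6 beside 15. F6 is equilibrated with 15 through the enol (HBr in AcOH) or by bromide exchange (LiBr, MeCN), 15 is separated by chromatography and F6 is recycled.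

3. Step 4. The hindered enamine may add slowly, the acetal oxygen may be lost by β-elimination from the enamine, or mismatched double stereodifferentiation may give poor facial selectivity. The fallback sets out from 8 and returns at 10 and 11. Condensation of 8 with (S)-1-amino-2-(methoxymethyl)pyrrolidine should give the hydrazone (2R,5S)-2-tert-butyl-5-[(2E)-2-{[(2S)-2-(methoxymethyl)pyrrolidin-1-yl]imino}ethyl]-5-methyl-1,3-dioxolan-4-one F7. Deprotonation with LiN(i-Pr)2 and auxiliary-controlled alkylation with 2-(2-iodoethyl)-2-methyl-1,3-dioxolane should give the α-alkylated hydrazone F8. Ozonolytic cleavage of the C=N bond should give (2R)-2-[(2R,4S)-2-tert-butyl-4-methyl-5-oxo-1,3-dioxolan-4-yl]-4-(2-methyl-1,3-dioxolan-2-yl)butanal F9. p-TsOH in wet acetone removes the ketal to give 10, which is closed to 11 under the acid conditions of step 4.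

Further compounds
F1 | step 15 | methyl (1R,3R)-3-bromo-2,2-dimethyl-6-oxocyclohexane-1-carboxylate (enantiomer of 28) | O=C1CC[C@@H](Br)C(C)(C)[C@H]1C(=O)OC
F2 | step 15 | methyl (1S,3R)-3-bromo-2,2-dimethyl-6-methylidenecyclohexane-1-carboxylate (enantiomer of 29) | C=C1CC[C@@H](Br)C(C)(C)[C@H]1C(=O)OC
F3 | step 15 | [(1S,3R)-3-bromo-2,2-dimethyl-6-methylidenecyclohexyl]methanol (enantiomer of 30) | C=C1CC[C@@H](Br)C(C)(C)[C@H]1CO
F4 | step 15 | [(1S,3R)-3-bromo-2,2-dimethyl-6-methylidenecyclohexyl]methyl acetate | C=C1CC[C@@H](Br)C(C)(C)[C@H]1COC(C)=O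
F5 | step 6 | (2R,5S)-2-tert-butyl-5-methyl-5-[(1S)-4-(trimethylsilyloxy)cyclohex-3-en-1-yl]-1,3-dioxolan-4-one | O=C1O[C@H](C(C)(C)C)O[C@@]1(C)[C@H]1CCC(O[Si](C)(C)C)=CC1
F6 | step 6 | (2R,4S)-2-bromo-4-[(2R,4S)-2-tert-butyl-4-methyl-5-oxo-1,3-dioxolan-4-yl]cyclohexan-1-one | O=C1O[C@H](C(C)(C)C)O[C@@]1(C)[C@H]1CCC(=O)[C@H](Br)C1
F7 | step 4 | (2R,5S)-2-tert-butyl-5-[(2E)-2-{[(2S)-2-(methoxymethyl)pyrrolidin-1-yl]imino}ethyl]-5-methyl-1,3-dioxolan-4-one | O=C1O[C@H](C(C)(C)C)O[C@@]1(C)C/C=N/N1CCC[C@H]1COC
F8 | step 4 | α-alkylated hydrazone: F7 bearing a 2-(2-methyl-1,3-dioxolan-2-yl)ethyl group on the carbon next to C=N | O=C1O[C@H](C(C)(C)C)O[C@@]1(C)[C@H](/C=N/N1CCC[C@H]1COC)CCC1(C)OCCO1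
F9 | step 4 | (2R)-2-[(2R,4S)-2-tert-butyl-4-methyl-5-oxo-1,3-dioxolan-4-yl]-4-(2-methyl-1,3-dioxolan-2-yl)butanal | O=C1O[C@H](C(C)(C)C)O[C@@]1(C)[C@H](C=O)CCC1(C)OCCO1
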